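**Retrosynthetic overview** (carotenoid numbering: ring C1–C6, chain C7 to C12′)
1. The base-labile β,γ-epoxy ketone is made last, by MnO2 oxidation of the C8 allylic alcohol after C3–O desilylation.
2. C11=C12: Horner–Wadsworth–Emmons olefination of a C15 allylic phosphonate with the commercial C10 dialdehyde.
3. C8–C9: Nozaki–Hiyama–Kishi coupling of the ring acetaldehyde (fragment A) with diethyl (E)-(3-iodobut-2-enyl)phosphonate (fragment B, from but-2-yn-1-ol).
4. Fragment A: one-carbon homologation (Wittig methylenation, hydroboration, oxidation) of the epoxy aldehyde obtained by Sharpless epoxidation of the allylic alcohol derived from the enol triflate of (4R,6R)-actinol.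
5. Ring order: the cyclohexane ring is bought with its carbinol stereocentre; the oxirane ring is the only ring formed (step 5).

Assumption: (4R,6R)-actinol, but-2-yn-1-ol and the C10 dialdehyde are bought; the C8 carbinol made in step 13 is carried as both epimers because step 16 converts it into the ketone.

**Fragment A**

Step 1
Reactants: 1 (4R,6R)-4-hydroxy-2,2,6-trimethylcyclohexan-1-one
Product: 2 (4R,6R)-4-[(tert-butyldimethylsilyl)oxy]-2,2,6-trimethylcyclohexan-1-one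
Conditions: TBSCl, imidazole, DMF, rt
Reagents that add atoms: tert-butyldimethylsilyl chloride, CC(C)(C)[Si](C)(C)Cl
Why: Imidazole-promoted silylation (silyl ether protection) of the only hydroxyl; no stereocentre is touched.

Step 2
Reactants: 2 (4R,6R)-4-[(tert-butyldimethylsilyl)oxy]-2,2,6-trimethylcyclohexan-1-one
Product: 4 (4R)-4-[(tert-butyldimethylsilyl)oxy]-2,6,6-trimethylcyclohex-1-en-1-yl trifluoromethanesulfonate, via lithium enolate 3 (not isolated)
Conditions: LiN(i-Pr)2, THF, −78 °C; then PhNTf2, −78 °C → rt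
Reagents that add atoms: N-phenylbis(trifluoromethanesulfonimide), O=S(=O)(N(c1ccccc1)S(=O)(=O)C(F)(F)F)C(F)(F)F
Why: The ketone has one α-hydrogen, so a single enolate forms and is trapped on oxygen (enolate O-triflation); the methyl-bearing stereocentre is erased on purpose and the carbinol centre is untouched.

Step 3
Reactants: 4 (4R)-4-[(tert-butyldimethylsilyl)oxy]-2,6,6-trimethylcyclohex-1-en-1-yl trifluoromethanesulfonate
Product: 5 methyl (4R)-4-[(tert-butyldimethylsilyl)oxy]-2,6,6-trimethylcyclohex-1-ene-1-carboxylate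
Conditions: Pd(OAc)2 (5 mol%), PPh3, CO (1 atm), Et3N, MeOH/DMF, 70 °C
Reagents that add atoms: carbon monoxide, [C-]#[O+]; methanol, CO
Why: Palladium-catalysed alkoxycarbonylation: zerovalent palladium inserts into the C–OTf bond, CO inserts and methanol cleaves the acyl complex.

Step 4
Reactants: 5 methyl (4R)-4-[(tert-butyldimethylsilyl)oxy]-2,6,6-trimethylcyclohex-1-ene-1-carboxylate
Product: 6 {(4R)-4-[(tert-butyldimethylsilyl)oxy]-2,6,6-trimethylcyclohex-1-en-1-yl}methanol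
Conditions: i-Bu2AlH (2.5 equiv), CH2Cl2, −78 → 0 °C
Reagents that add atoms: none
Why: Hydride reduction of the conjugated ester to the allylic alcohol (1,2-reduction); the silyl ether is inert.

Step 5
Reactants: 6 {(4R)-4-[(tert-butyldimethylsilyl)oxy]-2,6,6-trimethylcyclohex-1-en-1-yl}methanol
Product: 7 {(1R,4S,6R)-4-[(tert-butyldimethylsilyl)oxy]-2,2,6-trimethyl-7-oxabicyclo[4.1.0]heptan-1-yl}methanol
Conditions: Ti(Oi-Pr)4, D-(−)-diethyl tartrate, t-BuOOH, 4 Å MS, CH2Cl2, −20 °C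
Reagents that add atoms: tert-butyl hydroperoxide, CC(C)(C)OO
Why: Sharpless asymmetric epoxidation: the D-(−)-tartrate complex (the one giving 2R-type epoxy alcohols) delivers oxygen to the face anti to the silyloxy group, matched with the substrate bias, setting both oxirane carbons (5R,6R in carotenoid numbering).

Step 6
Reactants: 7 {(1R,4S,6R)-4-[(tert-butyldimethylsilyl)oxy]-2,2,6-trimethyl-7-oxabicyclo[4.1.0]heptan-1-yl}methanol
Product: 8 (1S,4S,6R)-4-[(tert-butyldimethylsilyl)oxy]-2,2,6-trimethyl-7-oxabicyclo[4.1.0]heptane-1-carbaldehyde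
Conditions: n-Pr4N[RuO4] (5 mol%), NMO, 4 Å MS, CH2Cl2, rt
Reagents that add atoms: none
Why: Ley–Griffith oxidation of the primary alcohol under neutral conditions gives a non-enolisable aldehyde and leaves the epoxide intact.

Step 7
Reactants: 8 (1S,4S,6R)-4-[(tert-butyldimethylsilyl)oxy]-2,2,6-trimethyl-7-oxabicyclo[4.1.0]heptane-1-carbaldehyde
Product: 9 (1S,4S,6R)-4-[(tert-butyldimethylsilyl)oxy]-1-ethenyl-2,2,6-trimethyl-7-oxabicyclo[4.1.0]heptane
Conditions: Ph3PCH3Br, t-BuOK, THF, 0 °C → rt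
Reagents that add atoms: methyltriphenylphosphonium bromide, [Br-].C[P+](c1ccccc1)(c1ccccc1)c1ccccc1
Why: Wittig methylenation with the small non-stabilised ylide converts the hindered aldehyde into the vinyl oxirane without touching a stereocentre.

Step 8
Reactants: 9 (1S,4S,6R)-4-[(tert-butyldimethylsilyl)oxy]-1-ethenyl-2,2,6-trimethyl-7-oxabicyclo[4.1.0]heptane
Product: 11 2-{(1S,4S,6R)-4-[(tert-butyldimethylsilyl)oxy]-2,2,6-trimethyl-7-oxabicyclo[4.1.0]heptan-1-yl}ethan-1-ol, via B-alkyl-9-BBN adduct 10 (not isolated)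
Conditions: 9-BBN, THF, 0 °C → rt; then 30% H2O2, 3 M NaOH, 0 °C
Reagents that add atoms: hydrogen peroxide, OO
Why: Brown hydroboration with bulky 9-BBN puts boron on the terminal carbon (anti-Markovnikov) and alkaline peroxide oxidation gives the primary alcohol, so C7 becomes CH2.

Step 9
Reactants: 11 2-{(1S,4S,6R)-4-[(tert-butyldimethylsilyl)oxy]-2,2,6-trimethyl-7-oxabicyclo[4.1.0]heptan-1-yl}ethan-1-ol
Product: 12 2-{(1S,4S,6R)-4-[(tert-butyldimethylsilyl)oxy]-2,2,6-trimethyl-7-oxabicyclo[4.1.0]heptan-1-yl}acetaldehyde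
Conditions: Dess–Martin periodinane, pyridine, CH2Cl2, 0 °C; used crude
Reagents that add atoms: none
Why: Dess–Martin oxidation under buffered, non-basic conditions gives the β,γ-epoxy aldehyde without triggering β-elimination of the epoxide.

**Fragment B**

Step 10
Reactants: 13 but-2-yn-1-ol
Product: 15 (2E)-3-iodobut-2-en-1-ol, via alkenylzirconocene chloride 14 (not isolated)
Conditions: i-Bu2AlH (1 equiv), THF, 0 °C; Cp2Zr(H)Cl, rt; then I2, −78 → 0 °C
Reagents that add atoms: iodine, II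
Why: Hydrozirconation (Schwartz reagent) of the aluminium alkoxide is a syn addition that places zirconium on the carbon remote from oxygen, and iodinolysis with retention gives the E vinyl iodide.

Step 11
Reactants: 15 (2E)-3-iodobut-2-en-1-ol
Product: 16 (2E)-1-bromo-3-iodobut-2-ene
Conditions: PBr3 (0.4 equiv), Et2O, 0 °C
Reagents that add atoms: phosphorus tribromide, BrP(Br)Br
Why: SN2 bromination of the primary allylic alcohol; the alkene geometry is kept.

Step 12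
Reactants: 16 (2E)-1-bromo-3-iodobut-2-ene
Product: 17 diethyl [(2E)-3-iodobut-2-en-1-yl]phosphonate
Conditions: P(OEt)3, neat, 120 °C
Reagents that add atoms: triethyl phosphite, CCOP(OCC)OCC
Why: Michaelis–Arbuzov reaction at the allylic bromide; the vinyl iodide does not react.

**Assembly**

Step 13
Reactants: 12 2-{(1S,4S,6R)-4-[(tert-butyldimethylsilyl)oxy]-2,2,6-trimethyl-7-oxabicyclo[4.1.0]heptan-1-yl}acetaldehyde; 17 diethyl [(2E)-3-iodobut-2-en-1-yl]phosphonate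
Product: 19 diethyl [(2E)-5-{(1S,4S,6R)-4-[(tert-butyldimethylsilyl)oxy]-2,2,6-trimethyl-7-oxabicyclo[4.1.0]heptan-1-yl}-4-hydroxy-3-methylpent-2-en-1-yl]phosphonate, via alkenylchromium dichloride 18 (not isolated)
Conditions: CrCl2 (4 equiv), NiCl2 (2 mol%), DMSO, rt
Reagents that add atoms: none
Why: Nozaki–Hiyama–Kishi coupling: the nickel-catalysed alkenylchromium reagent adds only to the aldehyde with retention of the E geometry and tolerates phosphonate, epoxide and silyl ether; the new C8 carbinol forms as both epimers, which converge in step 16.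

Step 14
Reactants: 19 diethyl [(2E)-5-{(1S,4S,6R)-4-[(tert-butyldimethylsilyl)oxy]-2,2,6-trimethyl-7-oxabicyclo[4.1.0]heptan-1-yl}-4-hydroxy-3-methylpent-2-en-1-yl]phosphonate; 20 (2E,4E,6E)-2,7-dimethylocta-2,4,6-trienedial
Product: 22 (2E,4E,6E,8E,10E)-13-{(1S,4S,6R)-4-[(tert-butyldimethylsilyl)oxy]-2,2,6-trimethyl-7-oxabicyclo[4.1.0]heptan-1-yl}-12-hydroxy-2,7,11-trimethyltrideca-2,4,6,8,10-pentaenal, via dilithiated phosphonate 21 (not isolated)
Conditions: n-BuLi (2.1 equiv), DMPU, THF, −78 °C; then 20 (3 equiv), −78 → 0 °C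
Reagents that add atoms: none
Why: Horner–Wadsworth–Emmons olefination of the alkoxide/allylic phosphonate dianion with one aldehyde of the excess symmetrical dialdehyde builds C11=C12 with E selectivity; the free alkoxide prevents elimination at C8.

Step 15
Reactants: 22 (2E,4E,6E,8E,10E)-13-{(1S,4S,6R)-4-[(tert-butyldimethylsilyl)oxy]-2,2,6-trimethyl-7-oxabicyclo[4.1.0]heptan-1-yl}-12-hydroxy-2,7,11-trimethyltrideca-2,4,6,8,10-pentaenal
Product: 23 (2E,4E,6E,8E,10E)-12-hydroxy-13-[(1S,4S,6R)-4-hydroxy-2,2,6-trimethyl-7-oxabicyclo[4.1.0]heptan-1-yl]-2,7,11-trimethyltrideca-2,4,6,8,10-pentaenal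
Conditions: n-Bu4NF, AcOH, THF, 0 °C → rt
Reagents that add atoms: none
Why: Fluoride cleavage of the silyl ether (desilylation), buffered for the polyenal and done before the base-labile ketone exists.

Step 16
Reactants: 23 (2E,4E,6E,8E,10E)-12-hydroxy-13-[(1S,4S,6R)-4-hydroxy-2,2,6-trimethyl-7-oxabicyclo[4.1.0]heptan-1-yl]-2,7,11-trimethyltrideca-2,4,6,8,10-pentaenal
Product: 24 (2E,4E,6E,8E,10E)-13-[(1S,4S,6R)-4-hydroxy-2,2,6-trimethyl-7-oxabicyclo[4.1.0]heptan-1-yl]-2,7,11-trimethyl-12-oxotrideca-2,4,6,8,10-pentaenal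
Conditions: MnO2 (activated, excess), CH2Cl2, rt, dark
Reagents that add atoms: none
Why: Chemoselective allylic oxidation: MnO2 oxidises only the polyene-conjugated C8 alcohol and leaves the saturated ring alcohol, the epoxide and the aldehyde, so the labile β,γ-epoxy enone appears in the last, neutral step.

**Compound list**
1 | (4R,6R)-4-hydroxy-2,2,6-trimethylcyclohexan-1-one ((−)-actinol) | CC1(C)C[C@H](O)C[C@@H](C)C1=O | starting material
2 | (4R,6R)-4-[(tert-butyldimethylsilyl)oxy]-2,2,6-trimethylcyclohexan-1-one | CC1(C)C[C@H](O[Si](C)(C)C(C)(C)C)C[C@@H](C)C1=O | intermediate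
3 | lithium (4R)-4-[(tert-butyldimethylsilyl)oxy]-2,6,6-trimethylcyclohex-1-en-1-olate (lithium enolate of 2, not isolated) | [Li+].CC1=C([O-])C(C)(C)C[C@H](O[Si](C)(C)C(C)(C)C)C1 | intermediate
4 | (4R)-4-[(tert-butyldimethylsilyl)oxy]-2,6,6-trimethylcyclohex-1-en-1-yl trifluoromethanesulfonate | CC1=C(OS(=O)(=O)C(F)(F)F)C(C)(C)C[C@H](O[Si](C)(C)C(C)(C)C)C1 | intermediate
5 | methyl (4R)-4-[(tert-butyldimethylsilyl)oxy]-2,6,6-trimethylcyclohex-1-ene-1-carboxylate | COC(=O)C1=C(C)C[C@@H](O[Si](C)(C)C(C)(C)C)CC1(C)C | intermediate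
6 | {(4R)-4-[(tert-butyldimethylsilyl)oxy]-2,6,6-trimethylcyclohex-1-en-1-yl}methanol | OCC1=C(C)C[C@@H](O[Si](C)(C)C(C)(C)C)CC1(C)C | intermediate
7 | {(1R,4S,6R)-4-[(tert-butyldimethylsilyl)oxy]-2,2,6-trimethyl-7-oxabicyclo[4.1.0]heptan-1-yl}methanol (epoxide anti to the silyloxy group) | OC[C@@]12O[C@]1(C)C[C@@H](O[Si](C)(C)C(C)(C)C)CC2(C)C | intermediate
8 | (1S,4S,6R)-4-[(tert-butyldimethylsilyl)oxy]-2,2,6-trimethyl-7-oxabicyclo[4.1.0]heptane-1-carbaldehyde | O=C[C@@]12O[C@]1(C)C[C@@H](O[Si](C)(C)C(C)(C)C)CC2(C)C | intermediate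
9 | (1S,4S,6R)-4-[(tert-butyldimethylsilyl)oxy]-1-ethenyl-2,2,6-trimethyl-7-oxabicyclo[4.1.0]heptane | C=C[C@@]12O[C@]1(C)C[C@@H](O[Si](C)(C)C(C)(C)C)CC2(C)C | intermediate
10 | 9-(2-{(1S,4S,6R)-4-[(tert-butyldimethylsilyl)oxy]-2,2,6-trimethyl-7-oxabicyclo[4.1.0]heptan-1-yl}ethyl)-9-borabicyclo[3.3.1]nonane (not isolated) | B1(CC[C@@]34O[C@]3(C)C[C@@H](O[Si](C)(C)C(C)(C)C)CC4(C)C)C2CCCC1CCC2 | intermediate
11 | 2-{(1S,4S,6R)-4-[(tert-butyldimethylsilyl)oxy]-2,2,6-trimethyl-7-oxabicyclo[4.1.0]heptan-1-yl}ethan-1-ol | OCC[C@@]12O[C@]1(C)C[C@@H](O[Si](C)(C)C(C)(C)C)CC2(C)C | intermediate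
12 | 2-{(1S,4S,6R)-4-[(tert-butyldimethylsilyl)oxy]-2,2,6-trimethyl-7-oxabicyclo[4.1.0]heptan-1-yl}acetaldehyde | O=CC[C@@]12O[C@]1(C)C[C@@H](O[Si](C)(C)C(C)(C)C)CC2(C)C | intermediate
13 | but-2-yn-1-ol | CC#CCO | starting material
14 | diisobutylaluminium (2E)-3-[chlorobis(cyclopentadienyl)zirconio]but-2-en-1-olate (not isolated) | CC(C)C[Al](CC(C)C)OC/C=C(\C)[Zr](Cl)(C1C=CC=C1)C1C=CC=C1 | intermediate
15 | (2E)-3-iodobut-2-en-1-ol | OC/C=C(\C)I | intermediate
16 | (2E)-1-bromo-3-iodobut-2-ene | BrC/C=C(\C)I | intermediate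
17 | diethyl [(2E)-3-iodobut-2-en-1-yl]phosphonate | CCOP(=O)(OCC)C/C=C(\C)I | intermediate
18 | diethyl [(2E)-3-(dichlorochromio)but-2-en-1-yl]phosphonate (not isolated) | CCOP(=O)(OCC)C/C=C(\C)[Cr](Cl)Cl | intermediate
19 | diethyl [(2E)-5-{(1S,4S,6R)-4-[(tert-butyldimethylsilyl)oxy]-2,2,6-trimethyl-7-oxabicyclo[4.1.0]heptan-1-yl}-4-hydroxy-3-methylpent-2-en-1-yl]phosphonate (both carbinol epimers) | CCOP(=O)(OCC)C/C=C(\C)C(O)C[C@@]12O[C@]1(C)C[C@@H](O[Si](C)(C)C(C)(C)C)CC2(C)C | intermediate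
20 | (2E,4E,6E)-2,7-dimethylocta-2,4,6-trienedial (C10 dialdehyde) | O=C/C(C)=C/C=C/C=C(\C)C=O | starting material
21 | dilithio derivative of 19: lithium alkoxide, lithiated carbon next to phosphorus (not isolated) | [Li+].[Li+].CCOP(=O)(OCC)[CH-]/C=C(\C)C([O-])C[C@@]12O[C@]1(C)C[C@@H](O[Si](C)(C)C(C)(C)C)CC2(C)C | intermediate
22 | (2E,4E,6E,8E,10E)-13-{(1S,4S,6R)-4-[(tert-butyldimethylsilyl)oxy]-2,2,6-trimethyl-7-oxabicyclo[4.1.0]heptan-1-yl}-12-hydroxy-2,7,11-trimethyltrideca-2,4,6,8,10-pentaenal (both C12 epimers) | C\C(C=O)=C/C=C/C=C(C)/C=C/C=C(\C)C(O)C[C@@]12O[C@]1(C)C[C@@H](O[Si](C)(C)C(C)(C)C)CC2(C)C | intermediate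
23 | (2E,4E,6E,8E,10E)-12-hydroxy-13-[(1S,4S,6R)-4-hydroxy-2,2,6-trimethyl-7-oxabicyclo[4.1.0]heptan-1-yl]-2,7,11-trimethyltrideca-2,4,6,8,10-pentaenal (both C12 epimers) | C\C(C=O)=C/C=C/C=C(C)/C=C/C=C(\C)C(O)C[C@@]12O[C@]1(C)C[C@@H](O)CC2(C)C | intermediate
24 | (2E,4E,6E,8E,10E)-13-[(1S,4S,6R)-4-hydroxy-2,2,6-trimethyl-7-oxabicyclo[4.1.0]heptan-1-yl]-2,7,11-trimethyl-12-oxotrideca-2,4,6,8,10-pentaenal (CNP0310604.1; 3S,5R,6S in carotenoid numbering) | C\C(C=O)=C/C=C/C=C(C)/C=C/C=C(\C)C(=O)C[C@@]12O[C@]1(C)C[C@@H](O)CC2(C)C | target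

**Totals**
Total step count: 16. Longest linear sequence: 13 steps (steps 1–9, then 13–16); fragment B takes 3 steps (10–12).

**Three steps most likely to fail**

Step 8 (hydroboration of the vinyl oxirane). The borane may open the allylic epoxide instead of adding cleanly to the terminal carbon. The fallback sets out from 8 and comes back at 12, bypassing 9 to 11. Aldehyde 8 is treated with LiCH(Bpin)2 (from CH2(Bpin)2 and lithium 2,2,6,6-tetramethylpiperidide, THF, −78 → 0 °C; boron-Wittig olefination) to give the alkenyl boronate 2-[(E)-2-{(1S,4S,6R)-4-[(tert-butyldimethylsilyl)oxy]-2,2,6-trimethyl-7-oxabicyclo[4.1.0]heptan-1-yl}ethenyl]-4,4,5,5-tetramethyl-1,3,2-dioxaborolane F1. Oxidation of its C–B bond with NaBO3·4H2O in THF/H2O gives the enol, which tautomerises to aldehyde 12.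

Step 13 (Nozaki–Hiyama–Kishi coupling). The 2-iodoalkene is hindered, and the Lewis-acidic chromium salts may open the epoxide or eliminate the β,γ-epoxy aldehyde. The fallback sets out from 15 and 12 and comes back at 19, using an organolithium instead of chromium. Iodide 15 is converted into its dilithio derivative (n-BuLi 1 equiv, then t-BuLi 2 equiv, Et2O, −78 °C; iodine–lithium exchange) and added to 12 to give the diol (2E)-5-{(1S,4S,6R)-4-[(tert-butyldimethylsilyl)oxy]-2,2,6-trimethyl-7-oxabicyclo[4.1.0]heptan-1-yl}-3-methylpent-2-ene-1,4-diol F2. Only the primary allylic hydroxyl is brominated (CBr4, PPh3, CH2Cl2, −40 °C; Appel reaction) to give (3E)-5-bromo-1-{(1S,4S,6R)-4-[(tert-butyldimethylsilyl)oxy]-2,2,6-trimethyl-7-oxabicyclo[4.1.0]heptan-1-yl}-3-methylpent-3-en-2-ol F3. Displacement with NaP(O)(OEt)2 in THF at 0 °C (Michaelis–Becker reaction) gives 19.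

Step 14 (olefination of the hydroxy phosphonate dianion). The dianion may react sluggishly, condense twice with the dialdehyde, or give a poor E:Z ratio. The fallback sets out from 17 and 20 and comes back at 24; it olefinates before the C8 oxygen exists and then makes both carbonyls in one oxidation. Phosphonate 17 (n-BuLi, DMPU, THF, −78 °C) and excess 20 give (2E,4E,6E,8E,10E)-11-iodo-2,7-dimethyldodeca-2,4,6,8,10-pentaenal F4. NaBH4 in MeOH at 0 °C gives (2E,4E,6E,8E,10E)-11-iodo-2,7-dimethyldodeca-2,4,6,8,10-pentaen-1-ol F5. Coupling of F5 with 12 (CrCl2, NiCl2 cat., DMSO) gives (2E,4E,6E,8E,10E)-13-{(1S,4S,6R)-4-[(tert-butyldimethylsilyl)oxy]-2,2,6-trimethyl-7-oxabicyclo[4.1.0]heptan-1-yl}-2,7,11-trimethyltrideca-2,4,6,8,10-pentaene-1,12-diol F6. n-Bu4NF in THF gives the triol (2E,4E,6E,8E,10E)-13-[(1S,4S,6R)-4-hydroxy-2,2,6-trimethyl-7-oxabicyclo[4.1.0]heptan-1-yl]-2,7,11-trimethyltrideca-2,4,6,8,10-pentaene-1,12-diol F7. MnO2 in CH2Cl2 oxidises both allylic alcohols (secondary C8 and primary C12′) and leaves the ring alcohol, giving 24.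

**Further compounds**
F1 | step 8 | 2-[(E)-2-{(1S,4S,6R)-4-[(tert-butyldimethylsilyl)oxy]-2,2,6-trimethyl-7-oxabicyclo[4.1.0]heptan-1-yl}ethenyl]-4,4,5,5-tetramethyl-1,3,2-dioxaborolane | CC1(C)OB(/C=C/[C@@]23O[C@]2(C)C[C@@H](O[Si](C)(C)C(C)(C)C)CC3(C)C)OC1(C)C
F2 | step 13 | (2E)-5-{(1S,4S,6R)-4-[(tert-butyldimethylsilyl)oxy]-2,2,6-trimethyl-7-oxabicyclo[4.1.0]heptan-1-yl}-3-methylpent-2-ene-1,4-diol | OC/C=C(\C)C(O)C[C@@]12O[C@]1(C)C[C@@H](O[Si](C)(C)C(C)(C)C)CC2(C)C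
F3 | step 13 | (3E)-5-bromo-1-{(1S,4S,6R)-4-[(tert-butyldimethylsilyl)oxy]-2,2,6-trimethyl-7-oxabicyclo[4.1.0]heptan-1-yl}-3-methylpent-3-en-2-ol | BrC/C=C(\C)C(O)C[C@@]12O[C@]1(C)C[C@@H](O[Si](C)(C)C(C)(C)C)CC2(C)C
F4 | step 14 | (2E,4E,6E,8E,10E)-11-iodo-2,7-dimethyldodeca-2,4,6,8,10-pentaenal | C\C(C=O)=C/C=C/C=C(C)/C=C/C=C(\C)I
F5 | step 14 | (2E,4E,6E,8E,10E)-11-iodo-2,7-dimethyldodeca-2,4,6,8,10-pentaen-1-ol | C\C(CO)=C/C=C/C=C(C)/C=C/C=C(\C)I
F6 | step 14 | (2E,4E,6E,8E,10E)-13-{(1S,4S,6R)-4-[(tert-butyldimethylsilyl)oxy]-2,2,6-trimethyl-7-oxabicyclo[4.1.0]heptan-1-yl}-2,7,11-trimethyltrideca-2,4,6,8,10-pentaene-1,12-diol | C\C(CO)=C/C=C/C=C(C)/C=C/C=C(\C)C(O)C[C@@]12O[C@]1(C)C[C@@H](O[Si](C)(C)C(C)(C)C)CC2(C)C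
F7 | step 14 | (2E,4E,6E,8E,10E)-13-[(1S,4S,6R)-4-hydroxy-2,2,6-trimethyl-7-oxabicyclo[4.1.0]heptan-1-yl]-2,7,11-trimethyltrideca-2,4,6,8,10-pentaene-1,12-diol | C\C(CO)=C/C=C/C=C(C)/C=C/C=C(\C)C(O)C[C@@]12O[C@]1(C)C[C@@H](O)CC2(C)C
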